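The runs were computed with made-up constants.

Wednesday's flask cannot owe its chains to initiation step by step: each initiator puts one monomer into a chain, its charge is 4.93% of the solid monomer, and c(monomer in chains) reads 15.2% at 10.0 min. Living ends must be adding the rest.

| setting | Wednesday's | Monday's | flask |
|---|---|---|---|
| solid monomer | 1.5 M | 1.5 M | 1.5 M |
| initiator | 74 mM | 110 mM | 74 mM |
| temperature | 100 °C | 95 °C | 100 °C |
| remark | the very flask that is asked about, followed so far | run made earlier |  |
| time |  |  | 10 min |

| run | time / min | monomer in chains / % | solid monomer / % |
|---|---|---|---|
| Wednesday's | 0.833 | 7.2 | 15.1 |
| Wednesday's | 2.00 | 12.9 | 0.4 |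
| Wednesday's | 4.00 | 13.8 | 0.7 |
| Wednesday's | 10.0 | 15.2 | 0.6 |
| Monday's | 0.417 | 1.6 | 35.0 |
| Monday's | 1.00 | 7.5 | 7.3 |
| Monday's | 2.00 | 15.0 | 0 |
| Monday's | 5.00 | 18.0 | 1.1 |

(scatter of a reading: 0.5 percentage points)

- amber: at 10 min raise the temperature by 10 K, then wait 20 min
- red: at 10 min take out 90% of the monomer in chains then present, then wait 20 min
- blue: at 10 min add initiator, 100% of the amount charged, then wait 20 min
- green: change nothing and wait 20 min more

- percentages count the solid monomer that a species holds: one side product counts as two
- solid, in amounts per volume of the solution: solid monomer
- monomer in chains taken out counts as made
- on the list of suspects stand: free monomer + initiator -> living end + monomer in chains; free monomer + living end -> monomer in chains + living end; solid monomer <-> free monomer; free monomer + monomer in chains -> side product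
- at the start none of the solid monomer is in solution
- additions bring no volume worth counting

* monomer in chains, in percent of the solid monomer first charged, at 10 min
* the option that brings most further monomer in chains ("none" if no option brings more than 2 percentage points) (amber / red / blue / green / none)
* monomer in chains present, with what was taken out counted in, in percent of the solid monomer first charged, after amber
* monomer in chains present, with what was taken out counted in, in percent of the solid monomer first charged, after red

In Wednesday's flask the chains climb steeply to 7.2% at 0.833 min, while the solid monomer falls to 15.1%. The knee comes near 2.00 min, where the chains read 12.9% and the solid 0.4%. After it the chains gain 2.3 percentage points in 8.00 min. The last two readings average 14.5%, taken as the level, and the gap to it closes with a time constant of about 0.769 min. Chains and solid together leave 84.9% of the charge unseen. Free monomer beside living ends feeds chains, and the chains hold, so that share is read as side product.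

Growth goes with free monomer times living ends, and the side step with free monomer times chains. Free monomer multiplies both, so at one temperature, initiation apart, chains head for a multiple of the living ends. In Wednesday's flask 2.94 is the stall ratio, chains at the level per initiator charged. Monday's flask, cooler and with more initiator, gives 2.45 from its last reading. Amber, red, blue and green each work through free monomer, so this reckoning expects the level at 10 min, the same level after amber and red, and no gain of 2 points.

The forecast, a little higher, gives 15% now, 15.3% after amber, 15.7% after red and none as the best option, saying “so the flask is essentially exhausted”.

The flask gives 14.4% at 10 min, 14.4% after amber, 14.4% after red, and best option none.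

    free monomer + initiator → living end + monomer in chains (k = 0.0110 M⁻¹ s⁻¹, Ea = 66.0 kJ mol⁻¹)
    free monomer + living end → monomer in chains + living end, rate k2*[living end]*[free monomer] (k = 0.260 M⁻¹ s⁻¹, Ea = 62.0 kJ mol⁻¹)
    solid monomer ⇌ free monomer, rate k3*(cs3 - [free monomer]) while solid is left; crystals form when [free monomer] > cs3 (solubility = 1.20 M, k = 0.0650 s⁻¹)
    free monomer + monomer in chains → side product (k = 0.0550 M⁻¹ s⁻¹, Ea = 55.0 kJ mol⁻¹)
    (constants at 100 °C)

The side step is the main reason for the level: the same run without it puts >99.9% in chains, against 14.4%. Wednesday's flask holds 0.0504 M of living end at 10.0 min, so the stall ratio of 2.94 per initiator charged becomes a pure number, 4.32 chains per living end. A neighbour flask charged with 0.030 M of initiator holds 0.0258 M of living end. That multiple gives it 7.42% of its solid monomer in chains, and that neighbour flask stands at 7.87%.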